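**Retrosynthetic overview**
1. The target comes from its C3 aldehyde (the closed-ring aglycone aldehyde). This aldehyde is reduced last, which locks C2 and C3.
2. Dihydropyran ring B is cut at O1–C2. It forms by 6-endo oxa-Michael addition of a hydroxymethylene ester to an (E)-ethylidene enal, inside the open enol-dialdehyde that deglucosylation of oleuropein releases in the olive.
3. The open form and the hydroxytyrosyl ester arise in one event: acyl transfer from an enol δ-lactone (ring A) to unprotected hydroxytyrosol. The lactone replaces the glucoside mask and a lipase replaces the glucosidase.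
4. Ring A carries the only catalyst-set stereocentre (C4). It comes from a carbene-catalysed rearrangement of the enol ester of 4-methylhexadienoic acid and methyl propiolate, followed by allylic CH3 to CHO oxidation.
5. Ring order: temporary ring A first, then A is opened and B closed without isolating the open form. The dienoic acid comes from tiglic aldehyde and malonic acid.

Assumption: the sense of induction of the triazolium salt in step 2 is assigned by analogy. Both enantiomers are sold, so the one that gives (4S)-6 is used.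

**Step 1**
Reactants: 1 tiglic aldehyde, (E)-2-methylbut-2-enal; 2 malonic acid
Product: 3 (2E,4E)-4-methylhexa-2,4-dienoic acid
Conditions: pyridine, piperidine (cat.), 90 °C
Reagents that add atoms: none
Why: Knoevenagel–Doebner condensation, in which the alkylidene malonic acid loses CO2 to give the (2E)-acid, the (E)-trisubstituted alkene of 1 is untouched and no stereocentre is formed.

**Step 2**
Reactants: 3 (2E,4E)-4-methylhexa-2,4-dienoic acid; 4 methyl propiolate
Product: 6 methyl (4S)-4-[(2E)-but-2-en-2-yl]-2-oxo-3,4-dihydro-2H-pyran-5-carboxylate, via enol ester 5 (not isolated)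
Conditions: 4 (1.1 equiv), N-methylmorpholine (10 mol %), CH2Cl2, 0 °C to rt; evaporate; (5aS,10bR)-2-(2,4,6-trimethylphenyl)-5a,10b-dihydro-4H,6H-indeno[2,1-b][1,2,4]triazolo[4,3-d][1,4]oxazinium chloride (10 mol %), iPr2NEt (20 mol %), 4 Å MS, toluene, rt
Reagents that add atoms: none
Why: Amine-catalysed conjugate addition of the acid to the propiolate gives the (E)-β-acyloxyacrylate, which the carbene cleaves into an α,β-unsaturated acyl azolium and the formylacetate enolate; these recombine by 1,4-addition (Coates–Claisen type) and O-acylation (NHC-catalysed enol ester rearrangement), and the indane wall of the catalyst leaves one face of C-β open, so C4 is set as S.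

**Step 3**
Reactants: 6 methyl (4S)-4-[(2E)-but-2-en-2-yl]-2-oxo-3,4-dihydro-2H-pyran-5-carboxylate
Product: 7 methyl (4S)-4-[(2E)-1-oxobut-2-en-2-yl]-2-oxo-3,4-dihydro-2H-pyran-5-carboxylate
Conditions: SeO2 (1.2 equiv), 1,4-dioxane, 70 °C
Reagents that add atoms: selenium dioxide, O=[Se]=O
Why: Riley allylic oxidation (ene reaction, then [2,3]-sigmatropic shift) attacks only the electron-rich trisubstituted alkene, oxidises at its more substituted end with the usual CH3 over CH preference and goes on to the (E)-enal, while the non-acidic C4–H stereocentre is untouched.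

**Step 4**
Reactants: 7 methyl (4S)-4-[(2E)-1-oxobut-2-en-2-yl]-2-oxo-3,4-dihydro-2H-pyran-5-carboxylate; 8 hydroxytyrosol, 4-(2-hydroxyethyl)benzene-1,2-diol
Product: 10 methyl (2R,3S,4S)-4-{2-[2-(3,4-dihydroxyphenyl)ethoxy]-2-oxoethyl}-3-formyl-2-methyl-3,4-dihydro-2H-pyran-5-carboxylate, via open enol-dialdehyde 9 (not isolated)
Conditions: Candida antarctica lipase B on acrylic resin (Novozym 435), MTBE, 4 Å MS, 40 °C, Ar; filter; acetone/NaOAc–AcOH buffer pH 5 (1:1), rt, 2 h; EtOAc extraction, no chromatography
Reagents that add atoms: none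
Why: Proposed new method: ring A is a cyclic enol-ester (vinylogous anhydride) acyl donor that the serine of the lipase attacks only at the acyl carbon and passes only to the primary alcohol of 8, and the leaving group is the hydroxymethylene ester of 9, the natural open aglycone, which in water adds 6-endo (oxa-Michael) to C-β of the (E)-ethylidene enal through the conformer with the C4 side chain pseudo-axial (least A(1,2) strain against both flanking sp2 carbons) to give 2R under kinetic control, while the enolisable C3 settles trans to both neighbours (3S); the closest known reaction types are lipase acylation of hydroxytyrosol with vinyl esters, lipase alcoholysis of 3-substituted glutaric anhydrides, alcoholysis of dihydropyranones and the rearrangement of oleuropein aglycone after enzymatic deglucosylation.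

**Step 5**
Reactants: 10 methyl (2R,3S,4S)-4-{2-[2-(3,4-dihydroxyphenyl)ethoxy]-2-oxoethyl}-3-formyl-2-methyl-3,4-dihydro-2H-pyran-5-carboxylate (crude)
Product: 11 methyl (2R,3R,4S)-4-{2-[2-(3,4-dihydroxyphenyl)ethoxy]-2-oxoethyl}-3-(hydroxymethyl)-2-methyl-3,4-dihydro-2H-pyran-5-carboxylate
Conditions: NaBH4 (1.0 equiv), THF/MeOH 5:1, −78 to −50 °C, 30 min; AcOH, −50 °C; aq. citric acid work-up
Reagents that add atoms: none
Why: Chemoselective borohydride 1,2-reduction of the aldehyde leaves both esters and the vinylogous carbonate alone, the cold acidic quench prevents retro-oxa-Michael reaction, C3 epimerisation and translactonisation onto the side-chain ester, and no centre is changed (C3 goes from S to R only through CIP priorities).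

**Compound list**
1 | tiglic aldehyde, (E)-2-methylbut-2-enal | C/C=C(\C)C=O | starting material
2 | malonic acid | OC(=O)CC(=O)O | starting material
3 | (2E,4E)-4-methylhexa-2,4-dienoic acid | C/C=C(\C)/C=C/C(=O)O | intermediate
4 | methyl propiolate | C#CC(=O)OC | starting material
5 | (E)-3-methoxy-3-oxoprop-1-en-1-yl (2E,4E)-4-methylhexa-2,4-dienoate | C/C=C(\C)/C=C/C(=O)O/C=C/C(=O)OC | intermediate
6 | methyl (4S)-4-[(2E)-but-2-en-2-yl]-2-oxo-3,4-dihydro-2H-pyran-5-carboxylate | COC(=O)C1=COC(=O)C[C@H]1/C(C)=C/C | intermediate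
7 | methyl (4S)-4-[(2E)-1-oxobut-2-en-2-yl]-2-oxo-3,4-dihydro-2H-pyran-5-carboxylate | COC(=O)C1=COC(=O)C[C@H]1/C(C=O)=C\C | intermediate
8 | hydroxytyrosol | OCCc1ccc(O)c(O)c1 | starting material
9 | 2-(3,4-dihydroxyphenyl)ethyl (3S,4E)-4-formyl-3-[(1E)-1-hydroxy-3-methoxy-3-oxoprop-1-en-2-yl]hex-4-enoate | COC(=O)/C(=C/O)[C@@H](CC(=O)OCCc1ccc(O)c(O)c1)/C(C=O)=C\C | intermediate
10 | methyl (2R,3S,4S)-4-{2-[2-(3,4-dihydroxyphenyl)ethoxy]-2-oxoethyl}-3-formyl-2-methyl-3,4-dihydro-2H-pyran-5-carboxylate | COC(=O)C1=CO[C@H](C)[C@@H](C=O)[C@@H]1CC(=O)OCCc1ccc(O)c(O)c1 | intermediate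
11 | methyl (2R,3R,4S)-4-{2-[2-(3,4-dihydroxyphenyl)ethoxy]-2-oxoethyl}-3-(hydroxymethyl)-2-methyl-3,4-dihydro-2H-pyran-5-carboxylate | COC(=O)C1=CO[C@H](C)[C@@H](CO)[C@@H]1CC(=O)OCCc1ccc(O)c(O)c1 | target

**Total step count:** 5 (step 2 is a telescoped two-stage operation).
**Longest linear sequence:** 5 (1 → 3 → 6 → 7 → 10 → 11).

**Steps most likely to fail**

Step 4. The lipase may reject the β-branched lactone, or may prefer its other enantiomer. Closure may also drift to the thermodynamically favoured 2S epimer if 10 is left too long or meets silica. The fallback sets out from 7 and comes back at 10. It replaces acyl transfer by hydrolysis followed by an alkylative ester bond. Compound 7 is stirred in acetone/pH 5 buffer so that water opens the lactone to (3S,4E)-4-formyl-3-[(1E)-1-hydroxy-3-methoxy-3-oxoprop-1-en-2-yl]hex-4-enoic acid F1. This closes by the same oxa-Michael addition to [(2R,3S,4S)-3-formyl-5-(methoxycarbonyl)-2-methyl-3,4-dihydro-2H-pyran-4-yl]acetic acid F2. The crude acid is joined to 8 by a Mitsunobu esterification (PPh3, DIAD, THF, 0 °C). This activates only the primary aliphatic alcohol and takes the carboxylic acid, far more acidic than the catechol OH groups, as nucleophile, giving 10.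

Step 3. SeO2 may dehydrogenate ring A to the 2-pyranone, may attack the doubly allylic C4–H, or may hydrolyse the lactone through the water it forms. The fallback sets out from 4 and comes back at 7. It brings the aldehyde carbon in at the right oxidation level by C–C coupling instead of late C–H oxidation.
- Crotonaldehyde and Br2 (CH2Cl2, 0 °C) give 2,3-dibromobutanal F3, and Et3N eliminates HBr to give (Z)-2-bromobut-2-enal F4.
- HC(OMe)3 with TsOH (cat.) gives (Z)-2-bromo-1,1-dimethoxybut-2-ene F5.
- A Heck reaction with acrylic acid (Pd(OAc)2, P(o-tol)3, Et3N, MeCN, 80 °C) gives (2E,4E)-4-(dimethoxymethyl)hexa-2,4-dienoic acid F6.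
- Addition to 4 as in step 2 gives (E)-3-methoxy-3-oxoprop-1-en-1-yl (2E,4E)-4-(dimethoxymethyl)hexa-2,4-dienoate F7.
- The same carbene rearrangement gives methyl (4S)-4-[(2E)-1,1-dimethoxybut-2-en-2-yl]-2-oxo-3,4-dihydro-2H-pyran-5-carboxylate F8.
- Pyridinium tosylate in wet acetone at 0 °C frees the enal 7.

Step 2. The triazolylidene may be too weak a nucleophile for the enol ester, or the enantioselectivity may be low for a dienoyl azolium paired with formylacetate. The fallback sets out from 3 and comes back at 6. It changes from ion-pair rearrangement under carbene catalysis to an intermolecular Michael addition–lactonisation on a chiral acyl ammonium ion. DCC (0.5 equiv, CH2Cl2) turns 3 into (2E,4E)-4-methylhexa-2,4-dienoic anhydride F9. This reacts with methyl 3-hydroxyacrylate (freshly liberated from its commercial sodium salt) under (2R,3S)-3-isopropyl-2-phenyl-3,4-dihydro-2H-benzo[4,5]thiazolo[3,2-a]pyrimidine (5 mol %) and iPr2NEt in CH2Cl2 at −40 °C to give 6.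

**Further compounds**
F1 | step 4 | (3S,4E)-4-formyl-3-[(1E)-1-hydroxy-3-methoxy-3-oxoprop-1-en-2-yl]hex-4-enoic acid | COC(=O)/C(=C/O)[C@@H](CC(=O)O)/C(C=O)=C\C
F2 | step 4 | [(2R,3S,4S)-3-formyl-5-(methoxycarbonyl)-2-methyl-3,4-dihydro-2H-pyran-4-yl]acetic acid | COC(=O)C1=CO[C@H](C)[C@@H](C=O)[C@@H]1CC(=O)O
F3 | step 3 | 2,3-dibromobutanal (racemic) | CC(Br)C(Br)C=O
F4 | step 3 | (Z)-2-bromobut-2-enal | C/C=C(\Br)C=O
F5 | step 3 | (Z)-2-bromo-1,1-dimethoxybut-2-ene | C/C=C(\Br)C(OC)OC
F6 | step 3 | (2E,4E)-4-(dimethoxymethyl)hexa-2,4-dienoic acid | C/C=C(\C=C\C(=O)O)C(OC)OC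
F7 | step 3 | (E)-3-methoxy-3-oxoprop-1-en-1-yl (2E,4E)-4-(dimethoxymethyl)hexa-2,4-dienoate | C/C=C(\C=C\C(=O)O/C=C/C(=O)OC)C(OC)OC
F8 | step 3 | methyl (4S)-4-[(2E)-1,1-dimethoxybut-2-en-2-yl]-2-oxo-3,4-dihydro-2H-pyran-5-carboxylate | COC(=O)C1=COC(=O)C[C@H]1/C(C(OC)OC)=C\C
F9 | step 2 | (2E,4E)-4-methylhexa-2,4-dienoic anhydride | C/C=C(\C)/C=C/C(=O)OC(=O)/C=C/C(C)=C/C
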